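**Plan** (chain numbering: C1 = lactone carbonyl, C13 = carbon bearing the ring oxygen)
1. The retrosynthesis cuts C2–C3 (intramolecular Reformatsky), then the C1–O ester, the C10–C11 diene bond (silicon-to-palladium coupling), C6–OMe, C5–C6 (alkynide/epoxide) and C8–C9 (enolate alkylation).
2. Enabling feature: the lactone oxygen on C13 is allylic to C11=C12, so O, C13, C12 and C11 close with one silicon atom to a five-membered 2,5-dihydro-1,2-oxasilole in which Si on C11 can only lie cis to C13.
3. Forward: that ring is closed first by metathesis (step 3). Separately the C6–C10 alkyne and the C3–C5 epoxide are joined at C5–C6, and a second temporary oxasilolane ring through the C4 oxygen fixes C6=C7 before Si is exchanged for I and then OMe.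
4. The halves are joined at C10–C11 with opening of the oxasilole, the freed C13–OH is acylated, and the 14-membered ring (the only ring of the target) closes last at C2–C3.
5. Stereochemistry: C13 from catalytic asymmetric ethylation, C8 from auxiliary-controlled alkylation, C4 from Sharpless epoxidation, C2 by equilibration. Z-C11=C12 comes from the oxasilole ring and E-C6=C7 from syn-hydrosilylation, both passed on with retention.

Key step: step 3

Assumption: C2 is the methine of a 1,3-dicarbonyl and epimerises through the enol, so the 2R configuration is taken to be the more stable one in the 14-membered ring and is set by equilibration in step 20.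

**Oxasilole (C11–C13 unit)**

Step 1
Reactants: 1 methacrolein
Product: 2 (S)-2-methylpent-1-en-3-ol
Conditions: Et2Zn, (−)-MIB (5 mol %), hexanes/toluene, 0 °C
Reagents that add atoms: diethylzinc, CC[Zn]CC
Why: Amino-alcohol-catalysed enantioselective addition of a dialkylzinc to an aldehyde; the (−)-MIB–zinc complex should deliver ethyl to the Si face of the s-trans enal, which sets C13 as S.

Step 2
Reactants: 2 (S)-2-methylpent-1-en-3-ol; 3 chloro(dimethyl)vinylsilane
Product: 4 (S)-dimethyl[(2-methylpent-1-en-3-yl)oxy](vinyl)silane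
Conditions: Et3N, DMAP (cat.), CH2Cl2, 0 °C → rt
Reagents that add atoms: none
Why: O-Silylation of a secondary alcohol with a chlorosilane and amine base; the allylic stereocentre is not involved.

Step 3
Reactants: 4 (S)-dimethyl[(2-methylpent-1-en-3-yl)oxy](vinyl)silane
Product: 5 (S)-5-ethyl-2,2,4-trimethyl-2,5-dihydro-1,2-oxasilole
Conditions: Mo(=CHCMe2Ph)(=N-2,6-iPr2C6H3)[OCMe(CF3)2]2 (6 mol %), C6H6 (0.1 M), rt
Reagents that add atoms: none
Why: The molybdenum alkylidene should add to the unhindered Si-vinyl group by [2+2] cycloaddition and cycloreversion, and the resulting silyl-substituted alkylidene then adds intramolecularly to the 1,1-disubstituted alkene; cycloreversion releases the oxasilole and Mo=CH2, and ethylene leaves. The closest known reaction type is ring-closing metathesis of alkenyl dimethyl(vinyl)silyl ethers to cyclic alkenylsiloxanes with this class of molybdenum imido alkylidene. The one ring is closed as a five-membered ring by metathesis, with both carbons of the new C11=C12 bond inside the ring. No stereocentre is formed, and C13 is untouched because no bond to it is made or broken. The step needs cyclisation to beat intermolecular metathesis and needs a trisubstituted alkene to form: the short O–Si tether and moderate dilution favour ring closure, the highly active catalyst accepts both the vinylsilane and the gem-disubstituted alkene, and the five-membered ring can hold only the cis alkene, so Si on C11 is fixed cis to C13.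

**Alkyne (C6–C10 unit)**

Step 4
Reactants: 6 (R)-4-benzyl-3-propanoyl-1,3-oxazolidin-2-one; 7 2,3-dibromoprop-1-ene
Product: 8 (R)-4-benzyl-3-[(S)-4-bromo-2-methylpent-4-enoyl]-1,3-oxazolidin-2-one
Conditions: NaHMDS, THF, −78 °C; then 7, −78 → −40 °C
Reagents that add atoms: none
Why: Evans asymmetric alkylation; the chelated Z sodium enolate should be alkylated by the allylic bromide on the face opposite the benzyl group, which sets C8 as S, and the vinylic bromide is inert.

Step 5
Reactants: 8 (R)-4-benzyl-3-[(S)-4-bromo-2-methylpent-4-enoyl]-1,3-oxazolidin-2-one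
Product: 9 (S)-4-bromo-2-methylpent-4-en-1-ol
Conditions: LiBH4, MeOH (1 equiv), Et2O, 0 °C
Reagents that add atoms: none
Why: Reductive cleavage of the N-acyloxazolidinone with borohydride releases the primary alcohol and the auxiliary without affecting C8 or the vinyl bromide.

Step 6
Reactants: 9 (S)-4-bromo-2-methylpent-4-en-1-ol
Product: 10 (S)-4-bromo-2-methylpent-4-enal
Conditions: Dess–Martin periodinane, NaHCO3, CH2Cl2, 0 °C → rt; used crude
Reagents that add atoms: none
Why: Dess–Martin oxidation under bicarbonate buffer stops at the aldehyde and is mild enough to preserve the α-stereocentre.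

Step 7
Reactants: 10 (S)-4-bromo-2-methylpent-4-enal
Product: 11 (S)-5-bromo-3-methylhex-5-en-1-yne
Conditions: dimethyl (1-diazo-2-oxopropyl)phosphonate, K2CO3, MeOH, 0 °C → rt
Reagents that add atoms: dimethyl (1-diazo-2-oxopropyl)phosphonate, CC(=O)C(=[N+]=[N-])P(=O)(OC)OC
Why: Ohira–Bestmann (Seyferth–Gilbert) homologation converts the aldehyde into the terminal alkyne with one added carbon (C6); the mild carbonate conditions and low temperature should limit α-epimerisation.

**Epoxide (C3–C5 unit)**

Step 8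
Reactants: 12 2-methylenepropane-1,3-diol
Product: 13 2-({[tert-butyl(dimethyl)silyl]oxy}methyl)prop-2-en-1-ol
Conditions: NaH (1.0 equiv), THF, 0 °C; TBSCl (1.0 equiv), rt
Reagents that add atoms: tert-butyl(chloro)dimethylsilane, CC(C)(C)[Si](C)(C)Cl
Why: Monosilylation of a symmetrical diol through its sparingly soluble monosodium alkoxide (O-silylation) should stop after one silyl group.

Step 9
Reactants: 13 2-({[tert-butyl(dimethyl)silyl]oxy}methyl)prop-2-en-1-ol
Product: 14 (R)-[2-({[tert-butyl(dimethyl)silyl]oxy}methyl)oxiran-2-yl]methanol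
Conditions: Ti(OiPr)4 (10 mol %), D-(−)-diethyl tartrate (12 mol %), t-BuOOH, 4 Å MS, CH2Cl2, −20 °C
Reagents that add atoms: tert-butyl hydroperoxide, CC(C)(C)OO
Why: Sharpless asymmetric epoxidation; with D-(−)-tartrate the titanium-bound peroxide should be delivered to the face that gives the (R)-epoxy alcohol (the sense that turns methallyl alcohol into (R)-2-methylglycidol), which sets the future C4 with the free hydroxymethyl arm as the future C3.

Step 10
Reactants: 14 (R)-[2-({[tert-butyl(dimethyl)silyl]oxy}methyl)oxiran-2-yl]methanol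
Product: 15 (S)-tert-butyl(dimethyl)[(2-{[(triethylsilyl)oxy]methyl}oxiran-2-yl)methoxy]silane
Conditions: TESCl, imidazole, CH2Cl2, 0 °C
Reagents that add atoms: chlorotriethylsilane, CC[Si](CC)(CC)Cl
Why: Imidazole-mediated O-silylation; the neutral conditions avoid silyl migration between the two arms, which would invert the sense of the quaternary centre.

**Union and enol ether (C3–C10 fragment)**

Step 11
Reactants: 11 (S)-5-bromo-3-methylhex-5-en-1-yne; 15 (S)-tert-butyl(dimethyl)[(2-{[(triethylsilyl)oxy]methyl}oxiran-2-yl)methoxy]silane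
Product: 16 (2S,6S)-8-bromo-2-({[tert-butyl(dimethyl)silyl]oxy}methyl)-6-methyl-1-[(triethylsilyl)oxy]non-8-en-4-yn-2-ol
Conditions: 11, n-BuLi, THF, −78 °C; BF3·OEt2; then 15, −78 °C
Reagents that add atoms: none
Why: BF3-mediated opening of an epoxide by a lithium alkynide (SN2 at the unsubstituted epoxide carbon) forms C5–C6 and leaves the quaternary carbon untouched; the two β-silyloxy groups disfavour ionisation at the tertiary carbon.

Step 12
Reactants: 16 (2S,6S)-8-bromo-2-({[tert-butyl(dimethyl)silyl]oxy}methyl)-6-methyl-1-[(triethylsilyl)oxy]non-8-en-4-yn-2-ol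
Product: 18 (E)-alkylidene-1,2-oxasilolane (Si on C6 and O on C4 in one ring), via dimethylsilyl ether 17 (not isolated)
Conditions: (HMe2Si)2NH, 70 °C, then evaporate; Pt2(dvds)3 (0.5 mol %), THF, rt
Reagents that add atoms: 1,1,3,3-tetramethyldisilazane, C[SiH](C)N[SiH](C)C
Why: O-Silylation by the disilazane followed by platinum-catalysed intramolecular syn-hydrosilylation (5-exo-dig) should place Si on C6 and H on C7 on the same side, so C5 and C8 end up cis; the five-membered tether dictates the regiochemistry.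

Step 13
Reactants: 18 (E)-alkylidene-1,2-oxasilolane
Product: 20 (2S,4E,6S)-8-bromo-2-({[tert-butyl(dimethyl)silyl]oxy}methyl)-4-iodo-6-methyl-1-[(triethylsilyl)oxy]nona-4,8-dien-2-ol, via N-silylsuccinimide 19 (not isolated)
Conditions: NIS, MeCN–ClCH2CN (4:1), 0 °C, dark; then K2CO3, MeOH, 0 °C
Reagents that add atoms: N-iodosuccinimide, O=C1CCC(=O)N1I
Why: Iododesilylation of an alkenylsilane (electrophilic ipso substitution through a β-silyl cation) should replace Si by I with retention of alkene geometry; methanolysis then strips the silyl residue from the C4 oxygen.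

Step 14
Reactants: 20 (2S,4E,6S)-8-bromo-2-({[tert-butyl(dimethyl)silyl]oxy}methyl)-4-iodo-6-methyl-1-[(triethylsilyl)oxy]nona-4,8-dien-2-ol
Product: 21 (2S,4E,6S)-8-bromo-2-({[tert-butyl(dimethyl)silyl]oxy}methyl)-4-iodo-6-methyl-1,2-bis[(triethylsilyl)oxy]nona-4,8-diene
Conditions: TESOTf, 2,6-lutidine, CH2Cl2, −78 → 0 °C
Reagents that add atoms: triethylsilyl trifluoromethanesulfonate, CC[Si](CC)(CC)OS(=O)(=O)C(F)(F)F
Why: Silylation of a tertiary alcohol with a silyl triflate and a hindered pyridine base; it blocks the C4 hydroxyl, which would otherwise cyclise onto the alkenyl iodide under copper catalysis.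

Step 15
Reactants: 21 (2S,4E,6S)-8-bromo-2-({[tert-butyl(dimethyl)silyl]oxy}methyl)-4-iodo-6-methyl-1,2-bis[(triethylsilyl)oxy]nona-4,8-diene
Product: 22 (2S,4E,6S)-8-bromo-2-({[tert-butyl(dimethyl)silyl]oxy}methyl)-4-methoxy-6-methyl-1,2-bis[(triethylsilyl)oxy]nona-4,8-diene
Conditions: CuI (20 mol %), 3,4,7,8-tetramethyl-1,10-phenanthroline (40 mol %), Cs2CO3, MeOH (5 equiv), toluene, 80 °C
Reagents that add atoms: methanol, CO
Why: Copper-catalysed Ullmann-type C–O coupling of an alkenyl iodide with an alcohol proceeds with retention and should give the E enol ether (OMe cis to H on C7); the iodide is expected to react ahead of the 2-bromoalkene.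

**Endgame**

Step 16
Reactants: 5 (S)-5-ethyl-2,2,4-trimethyl-2,5-dihydro-1,2-oxasilole; 22 (2S,4E,6S)-8-bromo-2-({[tert-butyl(dimethyl)silyl]oxy}methyl)-4-methoxy-6-methyl-1,2-bis[(triethylsilyl)oxy]nona-4,8-diene
Product: 24 (3S,4Z,8S,9E,12S)-12-({[tert-butyl(dimethyl)silyl]oxy}methyl)-10-methoxy-4,8-dimethyl-6-methylidene-12,13-bis[(triethylsilyl)oxy]trideca-4,9-dien-3-ol, via dipotassium silanolate 23 (not isolated)
Conditions: 5, KOSiMe3 (2.2 equiv), DME, rt; then 22, Pd(PtBu3)2 (5 mol %), rt → 40 °C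
Reagents that add atoms: none
Why: Hiyama–Denmark cross-coupling; the silanolate formed by opening the strained Si–O bond should transfer C11 to palladium with retention after oxidative addition of the 2-bromoalkene, so the ring geometry becomes Z-C11=C12 and the C13 hydroxyl is released in the same operation.

Step 17
Reactants: 24 the Z-dienol; 25 2-bromopropanoyl bromide (racemic)
Product: 26 2-bromopropanoate of 24 (both C–Br epimers)
Conditions: pyridine, CH2Cl2, −20 → 0 °C
Reagents that add atoms: none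
Why: Acylation of the secondary allylic alcohol with an acid bromide and pyridine; the C–Br centre forms as a mixture, which is irrelevant because it becomes an enolate.

Step 18
Reactants: 26 2-bromopropanoate of 24
Product: 27 C3 aldehyde (13-oxo compound)
Conditions: (COCl)2, DMSO, CH2Cl2, −78 → −35 °C; then Et3N, −78 → 0 °C
Reagents that add atoms: none
Why: Swern-type oxidative desilylation; activated DMSO cleaves a primary triethylsilyl ether and oxidises it to the aldehyde in one operation, while the tertiary TES ether and the primary TBS ether are too hindered or too stable to react.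

Step 19
Reactants: 27 C3 aldehyde
Product: 28 14-membered β-hydroxy lactone (mixture at C2 and C3)
Conditions: SmI2 (3 equiv), THF, −78 °C, slow addition of 27 (final 0.003 M)
Reagents that add atoms: none
Why: Samarium diiodide-mediated intramolecular Reformatsky reaction; reduction of the α-bromo ester gives a samarium enolate that should add to the non-enolisable aldehyde and close the 14-membered ring, with C2 and C3 formed as mixtures that the next step removes.

Step 20
Reactants: 28 14-membered β-hydroxy lactone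
Product: 29 bis-silylated β-keto lactone (2R)
Conditions: Dess–Martin periodinane, NaHCO3, CH2Cl2, 0 °C → rt; then Et3N (cat.), CH2Cl2, rt
Reagents that add atoms: none
Why: Dess–Martin oxidation gives the β-keto lactone; C2, now a 1,3-dicarbonyl methine, should equilibrate through the enol to the more stable 2R epimer.

Step 21
Reactants: 29 bis-silylated β-keto lactone
Product: 30 CNP0325854.3
Conditions: TBAF–AcOH (1:1), THF, 0 °C → rt
Reagents that add atoms: none
Why: Fluoride-mediated cleavage of both silyl ethers, buffered with acetic acid so that neither the acid-labile enol ether nor the base-labile β-keto lactone and α-ketol are harmed.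

**Compound list** (names use IUPAC locants; the discussion uses the chain numbering C1–C13)

1 | methacrolein | C=C(C)C=O | starting material
2 | (S)-2-methylpent-1-en-3-ol | C=C(C)[C@H](CC)O | intermediate
3 | chloro(dimethyl)vinylsilane | C=C[Si](C)(C)Cl | starting material
4 | (S)-dimethyl[(2-methylpent-1-en-3-yl)oxy](vinyl)silane | C=C(C)[C@H](CC)O[Si](C)(C)C=C | intermediate
5 | (S)-5-ethyl-2,2,4-trimethyl-2,5-dihydro-1,2-oxasilole | CC[C@@H]1O[Si](C)(C)C=C1C | intermediate
6 | (R)-4-benzyl-3-propanoyl-1,3-oxazolidin-2-one | CCC(=O)N1[C@H](Cc2ccccc2)COC1=O | starting material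
7 | 2,3-dibromoprop-1-ene | C=C(Br)CBr | starting material
8 | (R)-4-benzyl-3-[(S)-4-bromo-2-methylpent-4-enoyl]-1,3-oxazolidin-2-one | C=C(Br)C[C@H](C)C(=O)N1[C@H](Cc2ccccc2)COC1=O | intermediate
9 | (S)-4-bromo-2-methylpent-4-en-1-ol | C=C(Br)C[C@H](C)CO | intermediate
10 | (S)-4-bromo-2-methylpent-4-enal | C=C(Br)C[C@H](C)C=O | intermediate
11 | (S)-5-bromo-3-methylhex-5-en-1-yne | C=C(Br)C[C@H](C)C#C | intermediate
12 | 2-methylenepropane-1,3-diol | C=C(CO)CO | starting material
13 | 2-({[tert-butyl(dimethyl)silyl]oxy}methyl)prop-2-en-1-ol | C=C(CO)CO[Si](C)(C)C(C)(C)C | intermediate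
14 | (R)-[2-({[tert-butyl(dimethyl)silyl]oxy}methyl)oxiran-2-yl]methanol | OC[C@]1(CO[Si](C)(C)C(C)(C)C)CO1 | intermediate
15 | (S)-tert-butyl(dimethyl)[(2-{[(triethylsilyl)oxy]methyl}oxiran-2-yl)methoxy]silane | CC[Si](CC)(CC)OC[C@]1(CO[Si](C)(C)C(C)(C)C)CO1 | intermediate
16 | (2S,6S)-8-bromo-2-({[tert-butyl(dimethyl)silyl]oxy}methyl)-6-methyl-1-[(triethylsilyl)oxy]non-8-en-4-yn-2-ol | C=C(Br)C[C@H](C)C#CC[C@](O)(CO[Si](CC)(CC)CC)CO[Si](C)(C)C(C)(C)C | intermediate
17 | dimethylsilyl (Si–H) ether of 16 at the tertiary oxygen | C=C(Br)C[C@H](C)C#CC[C@](O[SiH](C)C)(CO[Si](CC)(CC)CC)CO[Si](C)(C)C(C)(C)C | intermediate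
18 | (S,E)-3-[(S)-4-bromo-2-methylpent-4-en-1-ylidene]-5-({[tert-butyl(dimethyl)silyl]oxy}methyl)-2,2-dimethyl-5-{[(triethylsilyl)oxy]methyl}-1,2-oxasilolane | C=C(Br)C[C@H](C)/C=C1\C[C@](CO[Si](CC)(CC)CC)(CO[Si](C)(C)C(C)(C)C)O[Si]1(C)C | intermediate
19 | 1-({[(2S,4E,6S)-8-bromo-2-({[tert-butyl(dimethyl)silyl]oxy}methyl)-4-iodo-6-methyl-1-[(triethylsilyl)oxy]nona-4,8-dien-2-yl]oxy}dimethylsilyl)pyrrolidine-2,5-dione | C=C(Br)C[C@H](C)/C=C(/I)C[C@](O[Si](C)(C)N1C(=O)CCC1=O)(CO[Si](CC)(CC)CC)CO[Si](C)(C)C(C)(C)C | intermediate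
20 | (2S,4E,6S)-8-bromo-2-({[tert-butyl(dimethyl)silyl]oxy}methyl)-4-iodo-6-methyl-1-[(triethylsilyl)oxy]nona-4,8-dien-2-ol | C=C(Br)C[C@H](C)/C=C(/I)C[C@](O)(CO[Si](CC)(CC)CC)CO[Si](C)(C)C(C)(C)C | intermediate
21 | (2S,4E,6S)-8-bromo-2-({[tert-butyl(dimethyl)silyl]oxy}methyl)-4-iodo-6-methyl-1,2-bis[(triethylsilyl)oxy]nona-4,8-diene | C=C(Br)C[C@H](C)/C=C(/I)C[C@](O[Si](CC)(CC)CC)(CO[Si](CC)(CC)CC)CO[Si](C)(C)C(C)(C)C | intermediate
22 | (2S,4E,6S)-8-bromo-2-({[tert-butyl(dimethyl)silyl]oxy}methyl)-4-methoxy-6-methyl-1,2-bis[(triethylsilyl)oxy]nona-4,8-diene | C=C(Br)C[C@H](C)/C=C(/OC)C[C@](O[Si](CC)(CC)CC)(CO[Si](CC)(CC)CC)CO[Si](C)(C)C(C)(C)C | intermediate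
23 | dipotassium (S,Z)-1-[dimethyl(oxido)silyl]-2-methylpent-1-en-3-olate | CC[C@@H](/C(C)=C\[Si](C)(C)[O-])[O-].[K+].[K+] | intermediate
24 | (3S,4Z,8S,9E,12S)-12-({[tert-butyl(dimethyl)silyl]oxy}methyl)-10-methoxy-4,8-dimethyl-6-methylidene-12,13-bis[(triethylsilyl)oxy]trideca-4,9-dien-3-ol | C=C(/C=C(/C)[C@H](CC)O)C[C@H](C)/C=C(/OC)C[C@](O[Si](CC)(CC)CC)(CO[Si](CC)(CC)CC)CO[Si](C)(C)C(C)(C)C | intermediate
25 | 2-bromopropanoyl bromide (racemic) | CC(Br)C(=O)Br | starting material
26 | (3S,4Z,8S,9E,12S)-12-({[tert-butyl(dimethyl)silyl]oxy}methyl)-10-methoxy-4,8-dimethyl-6-methylidene-12,13-bis[(triethylsilyl)oxy]trideca-4,9-dien-3-yl 2-bromopropanoate (both C–Br epimers) | C=C(/C=C(/C)[C@H](CC)OC(=O)C(C)Br)C[C@H](C)/C=C(/OC)C[C@](O[Si](CC)(CC)CC)(CO[Si](CC)(CC)CC)CO[Si](C)(C)C(C)(C)C | intermediate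
27 | (3S,4Z,8S,9E,12R)-12-({[tert-butyl(dimethyl)silyl]oxy}methyl)-10-methoxy-4,8-dimethyl-6-methylidene-13-oxo-12-[(triethylsilyl)oxy]trideca-4,9-dien-3-yl 2-bromopropanoate (both C–Br epimers) | C=C(/C=C(/C)[C@H](CC)OC(=O)C(C)Br)C[C@H](C)/C=C(/OC)C[C@](O[Si](CC)(CC)CC)(C=O)CO[Si](C)(C)C(C)(C)C | intermediate
28 | (5R,7E,9S,12Z,14S)-5-({[tert-butyl(dimethyl)silyl]oxy}methyl)-14-ethyl-4-hydroxy-7-methoxy-3,9,13-trimethyl-11-methylidene-5-[(triethylsilyl)oxy]-1-oxacyclotetradeca-7,12-dien-2-one (mixture at ring C3 and C4) | C=C1/C=C(/C)[C@H](CC)OC(=O)C(C)C(O)[C@](O[Si](CC)(CC)CC)(CO[Si](C)(C)C(C)(C)C)C/C(OC)=C\[C@@H](C)C1 | intermediate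
29 | (3R,5R,7E,9S,12Z,14S)-5-({[tert-butyl(dimethyl)silyl]oxy}methyl)-14-ethyl-7-methoxy-3,9,13-trimethyl-11-methylidene-5-[(triethylsilyl)oxy]-1-oxacyclotetradeca-7,12-diene-2,4-dione | C=C1/C=C(/C)[C@H](CC)OC(=O)[C@H](C)C(=O)[C@](O[Si](CC)(CC)CC)(CO[Si](C)(C)C(C)(C)C)C/C(OC)=C\[C@@H](C)C1 | intermediate
30 | (3R,5R,7E,9S,12Z,14S)-14-ethyl-5-hydroxy-5-(hydroxymethyl)-7-methoxy-3,9,13-trimethyl-11-methylidene-1-oxacyclotetradeca-7,12-diene-2,4-dione (CNP0325854.3) | C=C1/C=C(/C)[C@H](CC)OC(=O)[C@H](C)C(=O)[C@](O)(CO)C/C(OC)=C\[C@@H](C)C1 | target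

**Step count**
Total: 21 steps. Longest linear sequence: 15 steps (4–7, 11–15, 16–21, from imide 6).

**Steps most likely to fail**

Step 15. The copper catalyst may also substitute the unhindered C10 bromide, and hot carbonate in methanol may strip the primary triethylsilyl ether, after which the freed alkoxide would cyclise onto C6. The fallback makes the C6–O bond oxidatively at room temperature. It sets out from iodide 21: iodine–lithium exchange (n-BuLi, Et2O, −78 °C, where the iodide exchanges far faster than the 2-bromoalkene) and quench with 2-isopropoxy-4,4,5,5-tetramethyl-1,3,2-dioxaborolane should give alkenyl pinacol boronate F1 with retention. Chan–Lam-type alkenyl etherification (Cu(OAc)2, Et3N, MeOH, air, rt) then exchanges boron for methoxy with retention and comes back to the route at 22.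

Step 16. Transmetalation from the ring-opened silanolate may be slow without fluoride, and the silanolate base may attack the primary triethylsilyl ether before coupling occurs. The fallback keeps the metathesis-derived ring as the source of geometry but joins the halves through boron. It sets out from 5 and 22: iododesilylation of 5 (NIS, MeCN, 0 °C; then K2CO3, MeOH) should give (S,Z)-1-iodo-2-methylpent-1-en-3-ol F2 with retention. Miyaura borylation of 22 (PdCl2(PPh3)2, B2pin2, KOPh, toluene, 50 °C) should give 2-alkenyl pinacol boronate F3. Suzuki–Miyaura coupling of F2 with F3 (Pd(PPh3)4, aq. K3PO4, THF, rt) comes back to the route at 24.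

Step 19. The samarium enolate may be protonated or may add intermolecularly, giving reduced ester or oligomers instead of the 14-membered ring. The fallback forms C2–C3 intermolecularly and closes the ring at the C1–O bond through an acylketene. It sets out from 22: oxidative desilylation under the conditions of step 18 should give aldehyde F4; Reformatsky addition of tert-butyl 2-bromopropanoate (Zn, THF) gives β-hydroxy tert-butyl ester F5; Dess–Martin oxidation gives β-keto tert-butyl ester F6. Coupling of F6 with silanolate 23 under the conditions of step 16 gives hydroxy β-keto ester F7. Heating F7 in toluene at high dilution should expel tert-butanol to give acylketene F8, which is trapped by the C13 hydroxyl and comes back to the route at 29.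

**Further compounds**

F1 | step 15 | (2S,4Z,6S)-8-bromo-2-({[tert-butyl(dimethyl)silyl]oxy}methyl)-6-methyl-4-(4,4,5,5-tetramethyl-1,3,2-dioxaborolan-2-yl)-1,2-bis[(triethylsilyl)oxy]nona-4,8-diene | C=C(Br)C[C@H](C)/C=C(/B1OC(C)(C)C(C)(C)O1)C[C@](O[Si](CC)(CC)CC)(CO[Si](CC)(CC)CC)CO[Si](C)(C)C(C)(C)C
F2 | step 16 | (S,Z)-1-iodo-2-methylpent-1-en-3-ol | CC[C@@H](/C(C)=C\I)O
F3 | step 16 | 2-[(4S,5E,8S)-8-({[tert-butyl(dimethyl)silyl]oxy}methyl)-6-methoxy-4-methyl-8,9-bis[(triethylsilyl)oxy]nona-1,5-dien-2-yl]-4,4,5,5-tetramethyl-1,3,2-dioxaborolane | C=C(B1OC(C)(C)C(C)(C)O1)C[C@H](C)/C=C(/OC)C[C@](O[Si](CC)(CC)CC)(CO[Si](CC)(CC)CC)CO[Si](C)(C)C(C)(C)C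
F4 | step 19 | (2R,4E,6S)-8-bromo-2-({[tert-butyl(dimethyl)silyl]oxy}methyl)-4-methoxy-6-methyl-2-[(triethylsilyl)oxy]nona-4,8-dienal | C=C(Br)C[C@H](C)/C=C(/OC)C[C@](O[Si](CC)(CC)CC)(C=O)CO[Si](C)(C)C(C)(C)C
F5 | step 19 | tert-butyl (4R,6E,8S)-10-bromo-4-({[tert-butyl(dimethyl)silyl]oxy}methyl)-3-hydroxy-6-methoxy-2,8-dimethyl-4-[(triethylsilyl)oxy]undeca-6,10-dienoate (mixture at C2 and C3) | C=C(Br)C[C@H](C)/C=C(/OC)C[C@](O[Si](CC)(CC)CC)(C(O)C(C)C(=O)OC(C)(C)C)CO[Si](C)(C)C(C)(C)C
F6 | step 19 | tert-butyl (4R,6E,8S)-10-bromo-4-({[tert-butyl(dimethyl)silyl]oxy}methyl)-6-methoxy-2,8-dimethyl-3-oxo-4-[(triethylsilyl)oxy]undeca-6,10-dienoate | C=C(Br)C[C@H](C)/C=C(/OC)C[C@](O[Si](CC)(CC)CC)(C(=O)C(C)C(=O)OC(C)(C)C)CO[Si](C)(C)C(C)(C)C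
F7 | step 19 | tert-butyl (4R,6E,8S,11Z,13S)-4-({[tert-butyl(dimethyl)silyl]oxy}methyl)-13-hydroxy-6-methoxy-2,8,12-trimethyl-10-methylidene-3-oxo-4-[(triethylsilyl)oxy]pentadeca-6,11-dienoate | C=C(/C=C(/C)[C@H](CC)O)C[C@H](C)/C=C(/OC)C[C@](O[Si](CC)(CC)CC)(C(=O)C(C)C(=O)OC(C)(C)C)CO[Si](C)(C)C(C)(C)C
F8 | step 19 | acylketene from F7 (2-methyl-3-oxoalk-1-en-1-one with the C13 hydroxyl free) | C=C(/C=C(/C)[C@H](CC)O)C[C@H](C)/C=C(/OC)C[C@](O[Si](CC)(CC)CC)(C(=O)C(C)=C=O)CO[Si](C)(C)C(C)(C)C
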